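The 3 questions ask for the top of the open-intermediate curve and for its first crossing, so I want the shortest way to that curve, and one ratio of two rates will do.

| flask | starting material | partner | protic impurity | remark | time |
|---|---|---|---|---|---|
| alpha | 0.025 M | 0.075 M | 2.5 mM | run made earlier |  |
| epsilon | 0.10 M | 0.075 M | 2.5 mM | run made earlier |  |
| flask | 0.050 M | 0.0750 M | 2.50 mM |  | 15 d |

| run | time / d | open intermediate / % | product / % |
|---|---|---|---|
| alpha | 0.167 | 71.1 | 3.1 |
| alpha | 0.417 | 75.3 | 18.1 |
| alpha | 0.833 | 52.4 | 44.9 |
| alpha | 1.67 | 15.2 | 82.3 |
| alpha | 4.00 | 0.4 | 96.0 |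
| alpha | 8.00 | 0.5 | 96.7 |
| alpha | 20.0 | 0 | 96.6 |
| epsilon | 0.167 | 71.3 | 2.9 |
| epsilon | 0.417 | 87.4 | 8.1 |
| epsilon | 0.833 | 81.5 | 15.6 |
| epsilon | 1.67 | 70.1 | 28.0 |
| epsilon | 4.00 | 46.4 | 51.1 |
| epsilon | 8.00 | 30.8 | 67.0 |
| epsilon | 20.0 | 24.3 | 75.7 |

(readings scatter by 0.5 percentage points)

- the best time, 15 d at the latest, for open intermediate
- the amount of open intermediate, in percent of the starting material charged, at that time
- the first time at which open intermediate reaches 41%, in the same percent

- a reading or a percentage of product counts all its forms, free or not

At 0.167 d, intermediate plus product reads 74.2% in the alpha run and 74.2% in the epsilon run, at two different charges, so I take the opening as first-order, and the logarithm of what remains gives 8.11 d⁻¹. Between 0.417 d and 0.833 d, product grows by 16.1 mM d⁻¹ in alpha and 18.0 mM d⁻¹ in epsilon, with about 16.0 mM and 84.5 mM of open intermediate present. I therefore read this drain as zero-order in open intermediate, about 17.1 mM d⁻¹ at the partner charge this flask shares. The drain divided by the opening rate of the charge is my drain ratio, 0.0421 for this flask.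

The flask's curve leaves zero at 406 mM d⁻¹, far faster than the drain, so I reckon the early rise as opening and put the first crossing at 0.0650 d. The curve bends over when opening has sunk to the drain, after the logarithm of the inverse ratio divided by the rate constant, 0.391 d. Missing at that top are the ratio as unopened starting material and the ratio times that logarithm as product, which leaves 82.5%. Partner is charged in excess, so I expect the curve of this flask to end near zero, as alpha did, reading 0.4% at 4.00 d.

The forecast says 0.37 d, 82% and 0.068 d, holding that “the peak comes where opening equals drain”; its time is a little earlier than mine.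

The flask gives 0.351 d, 81.9% and 0.0641 d, so the forecast stands.

    starting material → open intermediate (k = 0.00584 min⁻¹)
    partner → second intermediate (k = 2.03 × 10⁻⁴ min⁻¹)
    open intermediate + second intermediate → product (k = 0.160 M⁻¹ min⁻¹)
    starting material + protic impurity → quenched substrate (k = 0.0993 M⁻¹ min⁻¹)
    starting material + product ⇌ idle adduct, settled at all times (K = 8.85 M⁻¹)

At 0.351 d this flask still holds 4.89% starting material, against a drain ratio of 0.0421, or 4.21%. The neighbour with 0.20 M of starting material has the same partner charge, so the same drain over its larger charge gives a ratio of 0.0105 and a reckoned top of 94.2%. That neighbour's simulated top is 92.3%, and at 15.0 d it still holds 61.8% open intermediate, with 1.2% of its partner left.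

(The runs are simulated for an exercise, and the scatter is random.)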